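Everything rests on closing rings A and B together. The C5–C10 single bond and the C8=C9 double bond are made in one base-mediated vinylogous Michael addition/aldol condensation of an open chain. The step exploits the 1,3-relation between the C6 oxygen and the C8(Me)=C9 alkene in ring B, and the syn-axial C19 and C6 oxygens. C19 is carried as a carboxyl group that acylates the C6 enol. The precursor is therefore a 5-(2-oxopropylidene)butanolide (C4–C8, C17–C19) tied through C3–C1 to an (E)-enal (C10=C9–C11). This temporary lactone relays C4 to C5, steers dehydration to C9 and is finally reduced to both carbinols.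

Key step: step 10

Remark: all intermediates carry the labdane numbering of the target (C1–C10 decalin carbons, C11–C16 side chain, C17 on C8, C18 and C19 on C4, C20 on C10). Lactones 17 and 18 are drawn as the E-ylidene isomers; the Z isomers would enter the same dienolate in step 10.

Step 1
Reactants: 1 geraniol
Product: 2 geranyl tert-butyldimethylsilyl ether
Conditions: TBSCl, imidazole, CH2Cl2, 0 °C to rt
Reagents that add atoms: tert-butyldimethylsilyl chloride, CC(C)(C)[Si](C)(C)Cl
Why: Imidazole-promoted silyl ether formation masks the primary allylic C11 alcohol for the strongly basic steps that follow.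

Step 2
Reactants: 2 geranyl tert-butyldimethylsilyl ether
Product: 4 (4E)-6-[(tert-butyldimethylsilyl)oxy]-4-methylhex-4-enal, via secondary ozonide 3 (not isolated)
Conditions: O3 (about 1 equiv, Sudan Red 7B as end-point dye), CH2Cl2, −78 °C; then Me2S, −78 °C to rt
Reagents that add atoms: ozone, [O-][O+]=O
Why: In this chemoselective ozonolysis the remote, electron-rich trisubstituted alkene should react before the alkene deactivated by the allylic silyloxy group, and reductive work-up gives the aldehyde carbon that becomes C3.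

Step 3
Reactants: 4 (4E)-6-[(tert-butyldimethylsilyl)oxy]-4-methylhex-4-enal; 5 (4S)-4-benzyl-3-propanoyl-1,3-oxazolidin-2-one
Product: 7 (4S)-4-benzyl-3-[(2S,3R,6E)-8-{[tert-butyl(dimethyl)silyl]oxy}-3-hydroxy-2,6-dimethyloct-6-enoyl]-1,3-oxazolidin-2-one, via dibutylboron Z-enolate 6 (not isolated)
Conditions: Bu2BOTf, Et3N, CH2Cl2, 0 °C; 4, −78 to 0 °C; then pH 7 buffer, MeOH, H2O2
Reagents that add atoms: none
Why: In this Evans syn aldol reaction the Z-boron enolate reacts through a Zimmerman–Traxler chair on the face left open by the benzyl group, which sets C3 as R (the C4 centre formed here is erased in step 5).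

Step 4
Reactants: 7 Evans aldol adduct
Product: 8 2-(trimethylsilyl)ethyl (2S,3R,6E)-8-{[tert-butyl(dimethyl)silyl]oxy}-3-hydroxy-2,6-dimethyloct-6-enoate
Conditions: Me3SiCH2CH2OH, n-BuLi, THF, −20 to 0 °C; aq NH4Cl
Reagents that add atoms: 2-(trimethylsilyl)ethanol, C[Si](C)(C)CCO
Why: Alkoxide transesterification at the exocyclic imide carbonyl frees the auxiliary and installs a C19 ester that fluoride can later remove without touching other esters.

Step 5
Reactants: 8 β-hydroxy ester; 9 propargyl bromide
Product: 11 2-(trimethylsilyl)ethyl (2R,3R,6E)-8-{[tert-butyl(dimethyl)silyl]oxy}-3-hydroxy-2,6-dimethyl-2-(prop-2-yn-1-yl)oct-6-enoate, via dilithium alkoxide enolate 10 (not isolated)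
Conditions: LiN(i-Pr)2 (2.3 equiv), THF, −78 to −20 °C; 9, DMPU, −78 to −10 °C; aq NH4Cl
Reagents that add atoms: none
Why: In this Fráter–Seebach alkylation the lithium-chelated alkoxide enolate is attacked on the face anti to the C2 chain on C3, so the propargyl group (C5–C7) enters anti to the oxygen and sets the quaternary C4 with C18 cis and C19 trans to O3 in the later ring.

Step 6
Reactants: 11 quaternary β-hydroxy ester; 12 3-methylbutanoyl chloride
Product: 13 2-(trimethylsilyl)ethyl (2R,3R,6E)-8-{[tert-butyl(dimethyl)silyl]oxy}-2,6-dimethyl-3-[(3-methylbutanoyl)oxy]-2-(prop-2-yn-1-yl)oct-6-enoate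
Conditions: 12, pyridine, DMAP (cat.), CH2Cl2, 0 to 40 °C
Reagents that add atoms: none
Why: DMAP-catalysed acylation of the only free hydroxyl group installs the isovalerate of the target early, with retention at C3, so no later differentiation of three hydroxyl groups is needed.

Step 7
Reactants: 13 terminal alkyne; 14 acetyl chloride
Product: 15 2-(trimethylsilyl)ethyl (2R,3R,6E)-8-{[tert-butyl(dimethyl)silyl]oxy}-2,6-dimethyl-3-[(3-methylbutanoyl)oxy]-2-(4-oxopent-2-yn-1-yl)oct-6-enoate
Conditions: 14, PdCl2(PPh3)2 (cat.), CuI (cat.), Et3N, THF, rt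
Reagents that add atoms: none
Why: The acyl Sonogashira coupling of the terminal alkyne with the acid chloride adds C8 and C17 as an ynone under conditions that leave esters, silyl groups and the alkene alone.

Step 8
Reactants: 15 ynone
Product: 17 (1R,4E)-6-hydroxy-4-methyl-1-[(3R,5E)-3-methyl-2-oxo-5-(2-oxopropylidene)oxolan-3-yl]hex-4-en-1-yl 3-methylbutanoate, via ynone hydroxy acid 16 (not isolated)
Conditions: Bu4NF, THF, 0 °C to rt; aq NH4Cl
Reagents that add atoms: none
Why: Fluoride cleaves the silyl ether and the 2-(trimethylsilyl)ethyl ester in one pot, and the freed C19 carboxylate adds to the ynone β-carbon C6 (5-exo-dig oxa-Michael addition) to give the enol lactone, whose E isomer is the dipole-minimised, thermodynamic one.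

Step 9
Reactants: 17 lactone allylic alcohol
Product: 18 (1R,4E)-4-methyl-1-[(3R,5E)-3-methyl-2-oxo-5-(2-oxopropylidene)oxolan-3-yl]-6-oxohex-4-en-1-yl 3-methylbutanoate
Conditions: MnO2, CH2Cl2, rt
Reagents that add atoms: none
Why: MnO2 oxidises only the allylic alcohol, under neutral conditions, to the (E)-enal and keeps the alkene geometry and the acyl-transfer-prone lactone intact.

Step 10
Reactants: 18 enal lactone
Product: 21 tricyclic dienal lactone (3α-isovaleryloxy-11-oxo-12,13,14,15,16-pentanorlabda-6,8-dien-19,6-olide), via Michael adduct 19 (not isolated), via aldol adduct 20 (not isolated)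
Conditions: KOt-Bu (0.5 equiv), t-BuOH/THF 1:4 (0.002 M), 4 Å MS, 0 to 40 °C
Reagents that add atoms: none
Why: Proposed new method: in t-BuOH the enolates of 18 equilibrate, and the extended dienolate formed by γ-deprotonation at C5 (C5=C6(O-acyl)–C7=C8(O−)CH3) adds through C5 to C10 of the (E)-enal, the aldehyde enolate so formed (C9) attacks the C8 ketone, and E1cB loss of water gives the C8=C9 double bond, so that 19 and 20 are passed on the way to 21. The closest known reaction types are the Robinson annulation (Michael addition, then aldol condensation), vinylogous Michael additions of γ-enolisable enones and the base-mediated anionic Diels–Alder (double Michael) annulations of dienolates; an acyloxy-dienolate of a 5-ylidenebutanolide has not been used in this way. Ring A closes by a 6-(enolexo)-exo-trig Michael addition and ring B by a 6-(enolexo)-exo-trig aldol addition. C5 is controlled by C4, because the planar lactone holds C19 in the dienolate plane and the tether (C3) can deliver C10 only to the face on which it stands, which puts H5 cis to C18; C10 is controlled by the chair-like, tether-exo and formyl-endo arrangement of the (E)-enal, which places C20 anti to H5 (trans ring fusion) and keeps C9 away from the C19 carbonyl group. The step needs C5 rather than C17 or C7 as the nucleophilic site, 1,4- rather than 1,2-addition, and dehydration towards C9: only the C5-to-C10 union closes a six-membered ring, C7 is vinylic so water can leave only towards C9, and this irreversible last event drains all preceding equilibria. High dilution and molecular sieves should hold back intermolecular aldol reactions and hydrolysis of the pivalate-like enol lactone.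

Step 11
Reactants: 21 tricyclic dienal lactone; 22 methyltriphenylphosphonium bromide
Product: 23 vinyl triene lactone (3α-isovaleryloxy-13,14,15,16-tetranorlabda-6,8,11-trien-19,6-olide)
Conditions: 22, KN(SiMe3)2, THF, 0 °C; then 21, −78 to 0 °C
Reagents that add atoms: none
Why: Wittig methylenation adds C12, since the aldehyde reacts far faster with the ylide than the neopentyl lactone carbonyl or the isovalerate.

Step 12
Reactants: 24 2,2,6-trimethyl-4H-1,3-dioxin-4-one
Product: 26 2-(trimethylsilyl)ethyl 3-oxobutanoate, via acetylketene 25 (not isolated)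
Conditions: Me3SiCH2CH2OH, xylene, 130 °C
Reagents that add atoms: 2-(trimethylsilyl)ethanol, C[Si](C)(C)CCO
Why: Thermal retro-[4+2] cleavage of the dioxinone releases acetylketene, which the alcohol traps as the acetoacetate that holds C13–C16.

Step 13
Reactants: 26 2-(trimethylsilyl)ethyl 3-oxobutanoate
Product: 27 2-(trimethylsilyl)ethyl (2E)-3-{[(trifluoromethyl)sulfonyl]oxy}but-2-enoate
Conditions: Tf2O, aq Me4NOH, hexanes, 5 °C
Reagents that add atoms: trifluoromethanesulfonic anhydride, O=S(=O)(OS(=O)(=O)C(F)(F)F)C(F)(F)F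
Why: In this biphasic O-triflation the non-chelating tetramethylammonium ion leaves the β-keto ester enolate in its open, dipole-minimised form, so the triflate ends up trans to the ester (E), which fixes the later C13=C14 geometry.

Step 14
Reactants: 23 vinyl triene lactone; 27 (E)-enol triflate
Product: 29 2-(trimethylsilyl)ethyl (13E)-3α-isovaleryloxylabda-6,8,13-trien-19,6-olid-15-oate, via B-alkyl-9-BBN adduct 28 (not isolated)
Conditions: 9-BBN-H, THF, 0 °C to rt; then 27, Pd(dppf)Cl2 (cat.), aq K3PO4, DMF, rt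
Reagents that add atoms: none
Why: 9-BBN-H hydroborates only the terminal vinyl group in the anti-Markovnikov sense (boron on C12), and the B-alkyl Suzuki–Miyaura coupling joins C12 to C13 with retention of the triflate geometry, which gives the 13E enoate.

Step 15
Reactants: 29 dienol lactone ester
Product: 31 2-(trimethylsilyl)ethyl (13E)-6β,19-dihydroxy-3α-isovaleryloxylabda-8,13-dien-15-oate, via 6-oxo 19-alcohol 30 (not isolated)
Conditions: NaBH4 (excess), THF/i-PrOH 4:1, 0 °C to rt
Reagents that add atoms: none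
Why: This is the hydride reduction of a dienol ester (the reaction type that turns steroidal dienol acetates into homoallylic alcohols): hydride opens the activated enol lactone at C19 down to CH2OH, the released dienolate is protonated kinetically at C7 so the alkene stays at C8=C9, and ketone 30 is reduced from the open α face (the β face is shielded by C20 and C19), which sets 6β-OH, while the alkyl isovalerate and the conjugated ester are inert to NaBH4.

Step 16
Reactants: 31 diol ester
Product: 32 (13E)-6β,19-dihydroxy-3α-(3-methylbutanoyloxy)labda-8,13-dien-15-oic acid (CNP0274836.1)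
Conditions: Bu4NF, THF, 0 °C to rt; then 0.5 M HCl
Reagents that add atoms: none
Why: Fluoride-induced fragmentation of the 2-(trimethylsilyl)ethyl ester frees the C15 acid without hydrolytic conditions, and the isovalerate cannot migrate because O3 and C19 are antiperiplanar.

Compound list
1 | geraniol, (2E)-3,7-dimethylocta-2,6-dien-1-ol | CC(C)=CCC/C(C)=C/CO | starting material
2 | geranyl tert-butyldimethylsilyl ether | CC(C)=CCC/C(C)=C/CO[Si](C)(C)C(C)(C)C | intermediate
3 | secondary ozonide of the 6,7-alkene of 2 (1,2,4-trioxolane) | CC1(C)OOC(CC/C(C)=C/CO[Si](C)(C)C(C)(C)C)O1 | intermediate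
4 | (4E)-6-[(tert-butyldimethylsilyl)oxy]-4-methylhex-4-enal | O=CCC/C(C)=C/CO[Si](C)(C)C(C)(C)C | intermediate
5 | (4S)-4-benzyl-3-propanoyl-1,3-oxazolidin-2-one | CCC(=O)N1[C@@H](Cc2ccccc2)COC1=O | starting material
6 | dibutylboron Z-enolate of 5 | C/C=C(\OB(CCCC)CCCC)N1[C@@H](Cc2ccccc2)COC1=O | intermediate
7 | (4S)-4-benzyl-3-[(2S,3R,6E)-8-{[tert-butyl(dimethyl)silyl]oxy}-3-hydroxy-2,6-dimethyloct-6-enoyl]-1,3-oxazolidin-2-one | CC(C)(C)[Si](C)(C)OC/C=C(\C)CC[C@@H](O)[C@H](C)C(=O)N1[C@@H](Cc2ccccc2)COC1=O | intermediate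
8 | 2-(trimethylsilyl)ethyl (2S,3R,6E)-8-{[tert-butyl(dimethyl)silyl]oxy}-3-hydroxy-2,6-dimethyloct-6-enoate | CC(C)(C)[Si](C)(C)OC/C=C(\C)CC[C@@H](O)[C@H](C)C(=O)OCC[Si](C)(C)C | intermediate
9 | propargyl bromide, 3-bromoprop-1-yne | C#CCBr | starting material
10 | dilithium alkoxide enolate of 8 | [Li+].[Li+].CC(C)(C)[Si](C)(C)OC/C=C(\C)CC[C@@H]([O-])C(C)=C([O-])OCC[Si](C)(C)C | intermediate
11 | 2-(trimethylsilyl)ethyl (2R,3R,6E)-8-{[tert-butyl(dimethyl)silyl]oxy}-3-hydroxy-2,6-dimethyl-2-(prop-2-yn-1-yl)oct-6-enoate | CC(C)(C)[Si](C)(C)OC/C=C(\C)CC[C@@H](O)[C@](C)(C(=O)OCC[Si](C)(C)C)CC#C | intermediate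
12 | 3-methylbutanoyl chloride (isovaleryl chloride) | CC(C)CC(=O)Cl | starting material
13 | 3-O-isovalerate of 11 | CC(C)(C)[Si](C)(C)OC/C=C(\C)CC[C@@H](OC(=O)CC(C)C)[C@](C)(C(=O)OCC[Si](C)(C)C)CC#C | intermediate
14 | acetyl chloride | CC(=O)Cl | starting material
15 | ynone, 2-(4-oxopent-2-yn-1-yl) analogue of 13 | CC(C)(C)[Si](C)(C)OC/C=C(\C)CC[C@@H](OC(=O)CC(C)C)[C@](C)(C(=O)OCC[Si](C)(C)C)CC#CC(C)=O | intermediate
16 | ynone hydroxy acid (both silicon groups removed) | OC/C=C(\C)CC[C@@H](OC(=O)CC(C)C)[C@](C)(C(=O)O)CC#CC(C)=O | intermediate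
17 | (1R,4E)-6-hydroxy-4-methyl-1-[(3R,5E)-3-methyl-2-oxo-5-(2-oxopropylidene)oxolan-3-yl]hex-4-en-1-yl 3-methylbutanoate | OC/C=C(\C)CC[C@@H](OC(=O)CC(C)C)[C@]1(C)C(=O)O/C(=C/C(C)=O)C1 | intermediate
18 | (1R,4E)-4-methyl-1-[(3R,5E)-3-methyl-2-oxo-5-(2-oxopropylidene)oxolan-3-yl]-6-oxohex-4-en-1-yl 3-methylbutanoate | O=C/C=C(\C)CC[C@@H](OC(=O)CC(C)C)[C@]1(C)C(=O)O/C(=C/C(C)=O)C1 | intermediate
19 | Michael adduct: ring A closed (C5–C10), CH2CHO on C10, 5-(2-oxopropylidene) lactone kept | O=CC[C@@]2(C)CC[C@@H](OC(=O)CC(C)C)[C@](C)(C(=O)O3)[C@@H]2/C3=C\C(C)=O | intermediate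
20 | aldol adduct: ring B closed (C8–C9), 8-hydroxy-9-formyl, C8 and C9 configuration without consequence | CC1(O)C(C=O)[C@@]2(C)CC[C@@H](OC(=O)CC(C)C)[C@](C)(C(=O)O3)[C@@H]2C3=C1 | intermediate
21 | 3α-isovaleryloxy-11-oxo-12,13,14,15,16-pentanorlabda-6,8-dien-19,6-olide (trans A/B, 5α-H, 10β-CH3, 4α-CH3) | CC1=C(C=O)[C@@]2(C)CC[C@@H](OC(=O)CC(C)C)[C@](C)(C(=O)O3)[C@@H]2C3=C1 | intermediate
22 | methyltriphenylphosphonium bromide | C[P+](c1ccccc1)(c1ccccc1)c1ccccc1.[Br-] | starting material
23 | 3α-isovaleryloxy-13,14,15,16-tetranorlabda-6,8,11-trien-19,6-olide | CC1=C(C=C)[C@@]2(C)CC[C@@H](OC(=O)CC(C)C)[C@](C)(C(=O)O3)[C@@H]2C3=C1 | intermediate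
24 | 2,2,6-trimethyl-4H-1,3-dioxin-4-one | CC1=CC(=O)OC(C)(C)O1 | starting material
25 | acetylketene | CC(=O)C=C=O | intermediate
26 | 2-(trimethylsilyl)ethyl 3-oxobutanoate | CC(=O)CC(=O)OCC[Si](C)(C)C | intermediate
27 | 2-(trimethylsilyl)ethyl (2E)-3-{[(trifluoromethyl)sulfonyl]oxy}but-2-enoate | C/C(OS(=O)(=O)C(F)(F)F)=C\C(=O)OCC[Si](C)(C)C | intermediate
28 | B-alkyl-9-BBN adduct of 23 (boron on C12) | CC1=C(CCB4C5CCCC4CCC5)[C@@]2(C)CC[C@@H](OC(=O)CC(C)C)[C@](C)(C(=O)O3)[C@@H]2C3=C1 | intermediate
29 | 2-(trimethylsilyl)ethyl (13E)-3α-isovaleryloxylabda-6,8,13-trien-19,6-olid-15-oate | CC1=C(CC/C(C)=C/C(=O)OCC[Si](C)(C)C)[C@@]2(C)CC[C@@H](OC(=O)CC(C)C)[C@](C)(C(=O)O3)[C@@H]2C3=C1 | intermediate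
30 | 2-(trimethylsilyl)ethyl (13E)-19-hydroxy-3α-isovaleryloxy-6-oxolabda-8,13-dien-15-oate | CC1=C(CC/C(C)=C/C(=O)OCC[Si](C)(C)C)[C@@]2(C)CC[C@@H](OC(=O)CC(C)C)[C@](C)(CO)[C@@H]2C(=O)C1 | intermediate
31 | 2-(trimethylsilyl)ethyl (13E)-6β,19-dihydroxy-3α-isovaleryloxylabda-8,13-dien-15-oate | CC1=C(CC/C(C)=C/C(=O)OCC[Si](C)(C)C)[C@@]2(C)CC[C@@H](OC(=O)CC(C)C)[C@](C)(CO)[C@@H]2[C@H](O)C1 | intermediate
32 | (13E)-6β,19-dihydroxy-3α-(3-methylbutanoyloxy)labda-8,13-dien-15-oic acid (CNP0274836.1) | CC1=C(CC/C(C)=C/C(=O)O)[C@@]2(C)CC[C@@H](OC(=O)CC(C)C)[C@](C)(CO)[C@@H]2[C@H](O)C1 | target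

Total step count: 16. Longest linear sequence: 14 (steps 1–11 and 14–16; steps 12 and 13 form the side branch).

Steps most likely to fail

1. Step 10 (proposed new method).
What may go wrong:
- The enolate equilibrium may rest on the C17 side without cyclisation.
- Retro-Michael cleavage of the crowded C5–C10 bond may outrun the aldol closure.
- Exo/endo discrimination may be poor, which would erode the trans ring fusion.
- The water set free may open the enol lactone.

The fallback uses known chemistry only. It sets out from ynone 15 and comes back at 21. Luche reduction (NaBH4, CeCl3·7H2O, MeOH, −78 °C) should give propargylic alcohol F1. A gold-catalysed Meyer–Schuster rearrangement (Ph3PAuNTf2 cat., MeOH, toluene, rt) moves the oxygen to C6 and should give (E)-enone F2. Bu4NF then frees keto acid alcohol F3, and MnO2 oxidises it to enal keto acid F4. Azeotropic enol lactonisation (TsOH cat., toluene, Dean–Stark) should close propenylfuranone diene F5, in which C5=C6–C7=C8 is a 2-acyloxydiene held by the same lactone. A thermal intramolecular Diels–Alder reaction (toluene, BHT, sealed tube, 160 °C) should give cycloadduct aldehyde F6, with C5–C10 and C8–C9 formed together under the same facial and endo control. IBX dehydrogenation of the aldehyde (DMSO, 75 °C) then introduces C8=C9 and delivers 21.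

2. Step 15.
What may go wrong:
- Chemoselectivity among the four ester-type carbonyl groups may be lost.
- The solvent may open the lactone by solvolysis in place of hydride attack.
- The alkene may drift into conjugation with the C6 ketone before that hindered ketone is reduced.

The fallback sets out from 29 and comes back at 31. The enol lactone, the most electrophilic ester, is saponified (LiOH, 1 equiv, THF/H2O, 0 °C), and cold buffered acidification gives 6-oxo 19-acid F7. BH3·SMe2 (THF, 0 °C), which reduces carboxylic acids and ketones but not esters, should then turn C19 into CH2OH and reduce C6 from the α face to give 31.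

3. Step 14.
What may go wrong:
- Hydroboration of the hindered, conjugated vinyl group may be sluggish or unselective.
- The aqueous base may hydrolyse the triflate or the enol lactone.
- The enoate geometry may be lost during coupling.

The fallback sets out from 21, bypasses 23 and comes back at 29. Wittig reaction with Ph3P=CHC(O)CH3 (toluene, 80 °C) should give ionone-type dienone F8. Conjugate reduction with [(Ph3P)CuH]6 (benzene, rt) should saturate only C11=C12 and give methyl ketone F9. A Horner–Wadsworth–Emmons reaction with 2-(trimethylsilyl)ethyl (diethoxyphosphoryl)acetate and NaH (THF, 0 °C to rt) then builds the E-configured C13=C14 enoate 29. The minor Z isomer would be removed by chromatography.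

Further compounds
F1 | step 10 | propargylic alcohol (C8 carbinol, epimer mixture) from 15 | CC(C)(C)[Si](C)(C)OC/C=C(\C)CC[C@@H](OC(=O)CC(C)C)[C@](C)(C(=O)OCC[Si](C)(C)C)CC#CC(C)O
F2 | step 10 | (E)-enone with the ketone at C6 | CC(C)(C)[Si](C)(C)OC/C=C(\C)CC[C@@H](OC(=O)CC(C)C)[C@](C)(C(=O)OCC[Si](C)(C)C)CC(=O)/C=C/C
F3 | step 10 | keto acid alcohol | OC/C=C(\C)CC[C@@H](OC(=O)CC(C)C)[C@](C)(C(=O)O)CC(=O)/C=C/C
F4 | step 10 | enal keto acid | O=C/C=C(\C)CC[C@@H](OC(=O)CC(C)C)[C@](C)(C(=O)O)CC(=O)/C=C/C
F5 | step 10 | propenylfuranone diene, 3,3-disubstituted 5-[(E)-prop-1-enyl]furan-2(3H)-one | O=C/C=C(\C)CC[C@@H](OC(=O)CC(C)C)[C@@]1(C)C=C(/C=C/C)OC1=O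
F6 | step 10 | cycloadduct aldehyde (8,9-dihydro-21, C8 and C9 configuration without consequence) | CC1C(C=O)[C@@]2(C)CC[C@@H](OC(=O)CC(C)C)[C@](C)(C(=O)O3)[C@@H]2C3=C1
F7 | step 15 | 6-oxo 19-acid, (13E)-15-[2-(trimethylsilyl)ethoxy]-3α-isovaleryloxy-6,15-dioxolabda-8,13-dien-19-oic acid | CC1=C(CC/C(C)=C/C(=O)OCC[Si](C)(C)C)[C@@]2(C)CC[C@@H](OC(=O)CC(C)C)[C@](C)(C(=O)O)[C@@H]2C(=O)C1
F8 | step 14 | ionone-type dienone, (11E)-13-oxo-14,15-dinorlabda-6,8,11-trien-19,6-olide 3α-isovalerate | CC1=C(/C=C/C(C)=O)[C@@]2(C)CC[C@@H](OC(=O)CC(C)C)[C@](C)(C(=O)O3)[C@@H]2C3=C1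
F9 | step 14 | methyl ketone, 13-oxo-14,15-dinorlabda-6,8-dien-19,6-olide 3α-isovalerate | CC1=C(CCC(C)=O)[C@@]2(C)CC[C@@H](OC(=O)CC(C)C)[C@](C)(C(=O)O3)[C@@H]2C3=C1
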